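A plateau below full conversion tempts me to declare the enzyme dead, yet a working enzyme stops in the same way once its forward and backward flows cancel. The flask asked about is zeta itself, followed on; theta is its twin at a lower temperature.

in all of them: starting material 0.075 M; protic impurity 0.0225 M; free enzyme 0.55 µM
- zeta: temperature 37 °C; the very flask that is asked about, followed so far
- theta: temperature 22 °C; run made earlier
- flask: temperature 37 °C; time 8.0 d

| run | time / h | target / % |
|---|---|---|
| zeta | 12.0 | 26 |
| zeta | 30.0 | 42 |
| zeta | 72.0 | 45 |
| zeta | 144 | 39 |
| theta | 25.0 | 29 |
| theta | 60.0 | 48 |
| theta | 144 | 65 |
| theta | 288 | 64 |

(standard deviation of a reading: 1.5 percentage points)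

- south-west: change nothing and wait 4.0 d more
- north-west: at 8.0 d add free enzyme, 50.0% of the amount charged, then wait 4.0 d
- west: at 8.0 d take out 90% of the target then present, then wait 4.0 d

- what is taken out of target is counted as made
- additions bring no volume worth counting

- target, in percent of the starting material first charged, at 8.0 d
- which option adds most target ("none" when 2 percentage points or less is all one gets) (south-west / north-west / west / none)
- target present, with what was taken out counted in, in percent of the starting material first charged, after south-west
- target present, with what was taken out counted in, in percent of the starting material first charged, after north-west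

In zeta the target reads 45% at 72.0 h, then falls to 39% at 144 h. Neither a dead enzyme nor a balance gives that fall by itself, so I leave it to a slow loss of target running beside the main reaction. The fall does not choose between the two, and I commit to a balance as a working choice that these readings do not force.

I assume the impurity takes starting material one for one, and I charge it in full. That removes 30.0% of the charge and leaves a pool of 70.0% for target and starting material together. At the zeta reading of 72.0 h, before the fall, the pool splits into 45% target and 25.0% starting material. This gives 1.80 for the balance ratio, target over free starting material once the flows cancel, an apparent equilibrium constant, and it is a reading with that reading's scatter.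

More enzyme reaches the same ratio, so north-west should gain nothing over south-west. Taking target out does act, because the remaining pool splits again. Of what is removed, the share one over one plus the ratio comes back, 0.357. On 90% of the last reading that is 13 percentage points, above the margin of 2 points, so I answer west.

The forecast differs. It gives 35% now, 29.5% after south-west and 45% after north-west, and it picks north-west, on the ground that the plateau “suggests the catalyst dies, probably killed by the excess protic impurity”.

The flask gives 36.5% at 8.0 d, and west is best, adding 10 points, while south-west ends at 32.6% and north-west at 32.5%.

    free enzyme → unfolded enzyme (k = 2.30 × 10⁻⁷ s⁻¹, Ea = 241 kJ mol⁻¹)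
    complex ⇌ free enzyme + target (K = 0.190 M, k = 2.60 s⁻¹, Ea = 67.0 kJ mol⁻¹, ΔH = 3.00 kJ mol⁻¹)
    starting material + target → side product (k = 1.40 × 10⁻⁵ M⁻¹ s⁻¹, Ea = 86.0 kJ mol⁻¹)
    starting material + free enzyme ⇌ complex (K = 9.30 M⁻¹, k = 2600 M⁻¹ s⁻¹, Ea = 41.0 kJ mol⁻¹, ΔH = −50.0 kJ mol⁻¹)
    starting material + protic impurity → quenched substrate (k = 1.80 × 10⁻⁴ M⁻¹ s⁻¹, Ea = 55.0 kJ mol⁻¹)
    (constants at 37 °C)

At 192 h the flask still holds 76.8% of its catalyst as free enzyme, beside 20.1% starting material. The balance ratio times that starting material gives 36.2% target, against 36.5% found. The returning share on 90% of the flask's target gives 12 points, against 10 points found. The neighbour charged with 0.30 M of starting material ends with 15.0% of it, for which the ratio gives 27.0% target, and that neighbour holds 27.5%.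

All runs are calculated with constants of no real substance; scatter was added.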